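Per minute and litre, free D goes forward into Q and into D2, and it also binds to Q as D.Q; the flask is read for what holds most of the charged D.

    Q ⇌ L (K1 = 0.85, k1 = 0.16 min⁻¹)
    D → Q (k2 = 0.57 min⁻¹)
    D + D ⇌ D2 (K3 = 4.6 M⁻¹, k3 = 17 M⁻¹ min⁻¹)
    D + Q ⇌ D.Q, settled at all times (K4 = 4.3 M⁻¹)

| flask | D | time |
|---|---|---|
| noon | 0.20 M | 4.0 min |
| dawn | 0.20 M | 8.0 min |

* which of these there is most of at the end, counted by the D in it, noon (L / Q / D / D2)
* which of these there is most of at the end, counted by the D in it, dawn (L / Q / D / D2)
* amount of the one of these that there is most of at the end, in percent of the D charged, noon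
* amount of the one of these that there is most of at the end, in percent of the D charged, dawn

- percentages count the D that a species holds: one D2 or D.Q counts as two
- Q is meant together with its D.Q
- a doubled species enters its step squared and goes two at a time
- in an amount of Q, one D.Q counts as one Q
- run time (noon): 4.0 min

Step 2 uses D in proportion to c_D, while step 3 forward uses it in proportion to c_D squared, two at a time. Dividing the first rate by the second makes time drop out and leaves a selectivity factor, S = 0.57 min⁻¹ / (2 · 17 M⁻¹ min⁻¹ · c_D). It can be written S = c*/c_D, where c* is 0.01676 M, the crossover concentration, the c_D at which both routes take D equally fast. S counts the forward rate of step 3 alone.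

My own reckoning sets up three rows:

- c_D = 0.20 M, the charge: S = 0.0838
- c_D = 0.100 M: S = 0.168
- c_D = c*: S = one

The first row says that at the start about 11.9 D enter D2 for each D entering Q. But D2 splits back into D at 3.70 min⁻¹, faster than the 0.57 min⁻¹ of D into Q, so D2 acts as a reversible store and not as a loss. The second row shows S doubling as c_D halves. The last row marks where Q's route overtakes forward step 3. This reckoning gives an order of events and no yield.

The forecast gives 62.7% (60.5% to 65%) at noon and 61.5% (59% to 64%) at dawn, and says: “Q, counted with its D.Q, is largest at both times.”

The simulation gives Q with 55.9% at noon and Q with 60.4% at dawn, so the forecast's noon figure stands 6.8 percentage points high and its dawn figure within tolerance. At the noon end c_D is 0.0329 M, above c*, S is 0.509, and D2 holds 5.91%. A neighbour like noon but charged with 0.050 M of D starts at S = 0.335. It ends with c_D at 0.006881 M, below c*, and S at 2.44. That neighbour holds 1.14% in D2 and 62.9% in Q.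

The numbers are invented; the flask was simulated.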